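The earlier runs and the new flask stem from a simulated flask with made-up constants.

| flask | substrate | remark | time |
|---|---|---|---|
| south | 0.30 M | the very flask that is asked about, followed so far |  |
| north-east | 0.15 M | run made earlier |  |
| flask | 0.30 M |  | 4.0 h |

- south (time / min: intermediate B / %, target / %, substrate / %): 8.00: 26, 10, 0; 15.0: 35, 17, 0; 20.0: 32, 23, 2; 30.0: 21, 35, 0
- north-east (time / h: intermediate B / %, target / %, substrate / %): 0.250: 31, 19, 1; 0.500: 21, 36, 0; 1.33: 3, 52, 3; 3.00: 1, 51, 0

(standard deviation of a reading: 2 percentage points)

* time up to 4.0 h at which intermediate B stands highest
* the amount of intermediate B, in percent of the substrate charged, at that time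

- what is said of target includes crystals
- crystals is a solid; its amount is given per volume of the solution
- steps under discussion: target <-> isomer of the product; intermediate A -> intermediate B; crystals <-> target; substrate -> intermediate A; intermediate B -> target

Intermediate B at 21% after 30.0 min is a better number to work from than the hunch that the peak sits at the highest reading, 35% at 15.0 min. The north-east run, with 0.15 M against 0.30 M in the south flask, reads the same 21% at that time, so in percent the curve looks independent of the charge. Substrate reads 0% at the first south reading, so I take B as fed and drained by two first-order steps of about equal speed: B = x·e^(−x), with x = t/τ. Putting the hunch in as the first τ gives x = 2.00; then x = ln(x/B) returns 2.25. So τ, the chain time at which B peaks, is 0.222 h, and a further round gives 0.211 h. The two runs read 35% and 31% at 15.0 min, on average 33.0%; this curve peaks at 36.8%, higher than that average, so I take the height from the readings.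

The forecast says 0.27 h (0.21 h to 0.33 h) and 35% (32% to 38%), from “A smooth curve through the noisy points”, a later time than my τ.

The south flask gives its highest B, 32.5%, at 0.224 h, beside τ of 0.222 h. At 0.448 h, twice that time, it holds 23.9% of B; the curve through τ, scaled to the read height, gives 24.1% there.

    target ⇌ isomer of the product (K = 0.870, k = 0.00860 /s)
    intermediate A → intermediate B (k = 0.00110 /s)
    crystals ⇌ target, rate k3*(cs3 - [target]) while solid is left; crystals form when [target] > cs3 (solubility = 0.130 M, k = 5.40 /s)
    substrate → intermediate A (k = 0.320 /s)
    intermediate B → target (k = 0.00140 /s)

For the neighbour flask with 0.75 M of substrate, the same τ and height put B's peak near 0.222 h at 33.0%. The simulation gives that flask a highest B of 32.5%.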